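**Strategy.** Ring B is disconnected at C9–C10. The target offers a quaternary C10 next to tertiary C9, with C8 bearing the carboxyl carbon C17. A tertiary C10 radical, generated by hydrogen-atom transfer to the ring A alkene, can therefore add 6-endo to C9 of a C8=C9 alkylidene β-keto ester. That single operation closes ring B, forms C9–C10 and relays the C5 configuration to C10 and C9. The precursor is a monocyclic (Z)-alkylidene β-keto ester (C7 ketone, tert-butyl C17 ester), made by Knoevenagel union of an α-cyclogeranyl-type β-keto ester with the C9–C15 aldehyde from (S)-citronellol. The C15 acetate and the C13 centre are carried from the start.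

Key step: step 7

Remark: labdane numbering is used (ring A = C1–C5 and C10, ring B = C5–C10, side chain C11–C16, C17 = carboxyl carbon on C8); the (S)-oxazaborolidine is assumed to give the R carbinol by the usual large/small model, the antipodal catalyst being used if the sense were the reverse.

**Step 1**
Reactants: 1 2,4,4-trimethylcyclohex-2-en-1-one
Product: 2 (1R)-2,4,4-trimethylcyclohex-2-en-1-ol
Conditions: (S)-2-methyl-CBS-oxazaborolidine [(3aS)-1-methyl-3,3-diphenyltetrahydro-1H,3H-pyrrolo[1,2-c][1,3,2]oxazaborole] (10 mol %), BH3·SMe2 (0.6 equiv), THF, −20 °C, slow addition of 1; MeOH quench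
Reagents that add atoms: none
Why: Corey–Bakshi–Shibata reduction, in which the oxazaborolidine–borane complex binds the carbonyl anti to the larger 2-methylvinyl arm and delivers hydride to the face that gives the R carbinol (1,2-reduction only), so this centre is set by the catalyst.

**Step 2**
Reactants: 2 (1R)-2,4,4-trimethylcyclohex-2-en-1-ol; 3 triethyl orthoacetate
Product: 5 ethyl 2-[(1S)-2,6,6-trimethylcyclohex-2-en-1-yl]acetate, via mixed ketene acetal 4 (not isolated)
Conditions: MeC(OEt)3 (6 equiv), EtCO2H (10 mol %), 140 °C, EtOH distilled off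
Reagents that add atoms: triethyl orthoacetate (3), CCOC(C)(OCC)OCC
Why: Johnson–Claisen rearrangement, in which ketene acetal 4 undergoes a suprafacial [3,3] shift across the ring, so the new C–C bond forms next to the gem-dimethyl carbon on the face that carried the oxygen, turning the R carbinol centre into the S centre that becomes C5 and leaving the alkene at the future C1=C10.

**Step 3**
Reactants: 5 ethyl 2-[(1S)-2,6,6-trimethylcyclohex-2-en-1-yl]acetate; 6 tert-butyl acetate
Product: 8 tert-butyl 3-oxo-4-[(1S)-2,6,6-trimethylcyclohex-2-en-1-yl]butanoate, via lithium enolate 7 (not isolated)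
Conditions: LDA (LiN(i-Pr)2, 3.2 equiv), 6 (3.2 equiv), THF, −78 °C; then 5, −78 → 0 °C; aq NH4Cl
Reagents that add atoms: tert-butyl acetate (6), CC(=O)OC(C)(C)C
Why: Crossed Claisen condensation, in which the preformed lithium enolate 7 adds to the ethyl ester and the β-keto ester is withdrawn from the equilibrium as its enolate (hence the excess of 7), while the ring stereocentre, β to the new ketone, is not touched.

**Step 4**
Reactants: 9 (S)-citronellol
Product: 10 (3S)-3,7-dimethyloct-6-en-1-yl acetate
Conditions: Ac2O (1.3 equiv), pyridine (2 equiv), DMAP (5 mol %), CH2Cl2, 0 °C → rt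
Reagents that add atoms: acetic anhydride, CC(=O)OC(C)=O
Why: DMAP-catalysed esterification of the unhindered primary alcohol installs the acetate that the target carries at C15, the stereocentre being remote and unaffected.

**Step 5**
Reactants: 10 (3S)-3,7-dimethyloct-6-en-1-yl acetate
Product: 12 (3S)-3-methyl-6-oxohexyl acetate, via ozonide 11 (not isolated)
Conditions: O3, CH2Cl2, −78 °C; then Me2S (5 equiv), −78 °C → rt
Reagents that add atoms: ozone, O=[O+][O-]
Why: Ozonolysis (Criegee mechanism) cleaves the only alkene and Me2S reduces ozonide 11 to the aldehyde, the acetate being inert and the methyl-bearing centre lying γ to the new carbonyl, where it cannot epimerise.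

**Step 6**
Reactants: 8 tert-butyl 3-oxo-4-[(1S)-2,6,6-trimethylcyclohex-2-en-1-yl]butanoate; 12 (3S)-3-methyl-6-oxohexyl acetate
Product: 14 tert-butyl (2Z,6S)-8-acetoxy-6-methyl-2-{[(1S)-2,6,6-trimethylcyclohex-2-en-1-yl]acetyl}oct-2-enoate, via aldol adduct 13 (not isolated)
Conditions: piperidine (10 mol %), AcOH (10 mol %), 4 Å molecular sieves, CH2Cl2, 0 °C → rt; chromatography, any E isomer re-equilibrated with catalytic piperidine
Reagents that add atoms: none
Why: Knoevenagel condensation through the piperidine-derived iminium ion, adduct 13 and loss of water; reversible amine addition equilibrates the alkene geometry, and the Z isomer, with the ketone coplanar and anti to the chain and the bulky tert-butyl ester twisted beside it, is expected to dominate, no stereocentre being formed.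

**Step 7**
Reactants: 14 tert-butyl (2Z,6S)-8-acetoxy-6-methyl-2-{[(1S)-2,6,6-trimethylcyclohex-2-en-1-yl]acetyl}oct-2-enoate
Product: 17 tert-butyl (5S,8S,9S,10R,13S)-15-acetoxy-7-oxolabdan-17-oate, via C10 radical 15 (not isolated), via C8 radical 16 (not isolated)
Conditions: Fe(acac)3 (30 mol %), PhSiH3 (2.5 equiv), EtOH/ethylene glycol (5:1), 0.02 M, 60 °C, argon
Reagents that add atoms: none
Why: An iron hydride formed from Fe(acac)3 and PhSiH3 transfers a hydrogen atom to C1 of the electron-rich trisubstituted ring A alkene, giving tertiary C10 radical 15, which adds to C9, the β-carbon of the alkylidene β-keto ester, to give the doubly stabilised C8 radical 16; divalent iron reduces 16 to the enolate and ethanol protonates it, so the closest known reaction type is the iron-hydride reductive olefin coupling run intramolecularly (Giese-type cyclisation). Ring B closes 6-endo-trig, preferred over 5-exo because C9 is the electrophilic, less substituted terminus and attack at C8 would leave an unstabilised radical. C10 is controlled by C5: with the C5 arm equatorial on ring A, C9 should approach the radical equatorially, the axial path being blocked by the axial methyl on C4, which gives the trans ring fusion with the C10 methyl axial. C9 is controlled by the alkene geometry in a chair-like array: in the Z isomer the chain is anti to C7 and should end equatorial (9α-H). C8 is set last by protonation, should relax to the equatorial ester through the enol, and is erased again in step 8. The step needs hydrogen-atom transfer to the ring alkene to outrun hydride reduction of the acceptor, which the preference of the iron hydride for electron-rich alkenes and the fast intramolecular trap should secure.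

**Step 8**
Reactants: 17 tert-butyl (5S,8S,9S,10R,13S)-15-acetoxy-7-oxolabdan-17-oate
Product: 18 tert-butyl (5S,9R,10S,13S)-15-acetoxy-7-[(trifluoromethanesulfonyl)oxy]labd-7-en-17-oate
Conditions: i-Pr2NEt (3 equiv), Tf2O (1.5 equiv), CH2Cl2, −78 → 0 °C
Reagents that add atoms: trifluoromethanesulfonic anhydride, O=S(=O)(OS(=O)(=O)C(F)(F)F)C(F)(F)F
Why: Enol triflate formation, in which the β-keto ester enolises only between its two carbonyls, so O-sulfonylation fixes the double bond at C7=C8 and removes the C8 centre while C9 (not acidic), C5, C10 and C13 are untouched.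

**Step 9**
Reactants: 18 tert-butyl (5S,9R,10S,13S)-15-acetoxy-7-[(trifluoromethanesulfonyl)oxy]labd-7-en-17-oate
Product: 19 tert-butyl (5S,9R,10S,13S)-15-acetoxylabd-7-en-17-oate
Conditions: Pd(OAc)2 (5 mol %), PPh3 (10 mol %), HCO2H (3 equiv), n-Bu3N (4 equiv), DMF, 60 °C
Reagents that add atoms: none
Why: Palladium-catalysed formate reduction of a vinyl triflate, in which oxidative addition to zerovalent palladium, decarboxylation of bound formate to a palladium hydride and reductive elimination replace OTf by H without moving the C7=C8 bond or touching either ester.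

**Step 10**
Reactants: 19 tert-butyl (5S,9R,10S,13S)-15-acetoxylabd-7-en-17-oate
Product: 20 (5S,9R,10S,13S)-15-acetoxylabd-7-en-17-oic acid (CNP0412535.1)
Conditions: CF3CO2H/CH2Cl2 (1:4), 0 °C → rt
Reagents that add atoms: none
Why: Acidolysis of the tert-butyl ester through the tert-butyl cation, lost as isobutene, frees the C17 acid while the primary acetate and the conjugated C7=C8 bond should survive, giving the target.

**Compound list**
1 | 2,4,4-trimethylcyclohex-2-en-1-one | CC1=CC(C)(C)CCC1=O | starting material
2 | (1R)-2,4,4-trimethylcyclohex-2-en-1-ol | O[C@@H]1CCC(C)(C)C=C1C | intermediate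
3 | triethyl orthoacetate | CCOC(C)(OCC)OCC | starting material
4 | 1-ethoxy-1-{[(1R)-2,4,4-trimethylcyclohex-2-en-1-yl]oxy}ethene (mixed ketene acetal) | C=C(OCC)O[C@@H]1CCC(C)(C)C=C1C | intermediate (not isolated)
5 | ethyl 2-[(1S)-2,6,6-trimethylcyclohex-2-en-1-yl]acetate | CCOC(=O)C[C@H]1C(C)(C)CCC=C1C | intermediate
6 | tert-butyl acetate | CC(=O)OC(C)(C)C | starting material
7 | lithium 1-(tert-butoxy)ethenolate (lithium enolate of 6) | [Li]OC(=C)OC(C)(C)C | intermediate (not isolated)
8 | tert-butyl 3-oxo-4-[(1S)-2,6,6-trimethylcyclohex-2-en-1-yl]butanoate | CC(C)(C)OC(=O)CC(=O)C[C@H]1C(C)(C)CCC=C1C | intermediate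
9 | (S)-citronellol | OCC[C@@H](C)CCC=C(C)C | starting material
10 | (3S)-3,7-dimethyloct-6-en-1-yl acetate ((S)-citronellyl acetate) | CC(=O)OCC[C@@H](C)CCC=C(C)C | intermediate
11 | (3S)-5-(5,5-dimethyl-1,2,4-trioxolan-3-yl)-3-methylpentyl acetate (ozonide, epimers at the ring carbon) | CC(=O)OCC[C@@H](C)CCC1OOC(C)(C)O1 | intermediate (not isolated)
12 | (3S)-3-methyl-6-oxohexyl acetate | CC(=O)OCC[C@@H](C)CCC=O | intermediate
13 | tert-butyl (6S)-8-acetoxy-3-hydroxy-6-methyl-2-{[(1S)-2,6,6-trimethylcyclohex-2-en-1-yl]acetyl}octanoate (aldol adduct, mixture at C2 and C3) | CC(=O)OCC[C@@H](C)CCC(O)C(C(=O)OC(C)(C)C)C(=O)C[C@H]1C(C)(C)CCC=C1C | intermediate (not isolated)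
14 | tert-butyl (2Z,6S)-8-acetoxy-6-methyl-2-{[(1S)-2,6,6-trimethylcyclohex-2-en-1-yl]acetyl}oct-2-enoate (key-step precursor) | CC(=O)OCC[C@@H](C)CC/C=C(\C(=O)OC(C)(C)C)C(=O)C[C@H]1C(C)(C)CCC=C1C | intermediate
15 | tertiary C10 radical formed from 14 by hydrogen-atom transfer to C1 | CC(=O)OCC[C@@H](C)CC/C=C(\C(=O)OC(C)(C)C)C(=O)C[C@H]1C(C)(C)CCC[C]1C | intermediate (not isolated)
16 | C8 radical after closure of ring B | CC(=O)OCC[C@@H](C)CC[C@H]1[C](C(=O)OC(C)(C)C)C(=O)C[C@H]2C(C)(C)CCC[C@]12C | intermediate (not isolated)
17 | tert-butyl (5S,8S,9S,10R,13S)-15-acetoxy-7-oxolabdan-17-oate (trans-decalin; 5α-H, 9α-H, 10β-methyl, 8β-H) | CC(=O)OCC[C@@H](C)CC[C@H]1[C@H](C(=O)OC(C)(C)C)C(=O)C[C@H]2C(C)(C)CCC[C@]12C | intermediate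
18 | tert-butyl (5S,9R,10S,13S)-15-acetoxy-7-[(trifluoromethanesulfonyl)oxy]labd-7-en-17-oate | CC(=O)OCC[C@@H](C)CC[C@H]1C(C(=O)OC(C)(C)C)=C(OS(=O)(=O)C(F)(F)F)C[C@H]2C(C)(C)CCC[C@]12C | intermediate
19 | tert-butyl (5S,9R,10S,13S)-15-acetoxylabd-7-en-17-oate | CC(=O)OCC[C@@H](C)CC[C@H]1C(C(=O)OC(C)(C)C)=CC[C@H]2C(C)(C)CCC[C@]12C | intermediate
20 | (5S,9R,10S,13S)-15-acetoxylabd-7-en-17-oic acid, i.e. (1R,4aS,8aS)-1-[(3S)-5-acetoxy-3-methylpentyl]-5,5,8a-trimethyl-1,4,4a,5,6,7,8,8a-octahydronaphthalene-2-carboxylic acid | CC(=O)OCC[C@@H](C)CC[C@H]1C(C(=O)O)=CC[C@H]2C(C)(C)CCC[C@]12C | target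

**Totals.** Total step count: 10. Longest linear sequence: 8 steps (steps 1, 2, 3, 6, 7, 8, 9, 10).

**Steps most likely to fail**

Step 7. Face discrimination at C9 may be lost, because the chair-like closure may be only modestly favoured over a boat-like one and the alkylidene may scramble its geometry under the radical conditions. The fallback sets C9 by hydrogenation instead of by the ring closure. It sets out from 14: the cyclisation is run as in step 7 and the mixture of 17 and its C9 epimer, tert-butyl 15-acetoxy-7-oxo-9-epi-labdan-17-oate F1, is taken on unseparated. PhSeCl and pyridine in CH2Cl2 should selenenylate C8 of both epimers anti to the C9 chain, giving tert-butyl 15-acetoxy-7-oxo-8-(phenylselanyl)labdan-17-oate F2. H2O2 should then trigger selenoxide syn-elimination toward C9, the only β-hydrogen, to give the enone ester tert-butyl 15-acetoxy-7-oxolabd-8-en-17-oate F3, in which C9 is no longer stereogenic. Hydrogenation (H2, Pd/C, EtOAc) should add from the α face, opposite the axial C10 methyl, and after enol equilibration at C8 the sequence comes back to the route at 17.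

Step 6. The alkylidene β-keto ester may take up a second molecule of 8 by Michael addition, drift out of conjugation through its dienol, or settle to an unfavourable mixture of geometries in the presence of the amine. The fallback makes the C8–C9 bond by alkylation and introduces the double bond afterwards, with no amine present. It sets out from 12 and 8. NaBH4 (MeOH, 0 °C) should reduce 12 to (3S)-6-hydroxy-3-methylhexyl acetate F4, and I2, PPh3 and imidazole (Appel-type iodination) should give (3S)-6-iodo-3-methylhexyl acetate F5. K2CO3 in acetone should C-alkylate 8 with this iodide to tert-butyl (6S)-8-acetoxy-6-methyl-2-{[(1S)-2,6,6-trimethylcyclohex-2-en-1-yl]acetyl}octanoate F6. NaH then PhSeCl (THF, 0 °C) should give tert-butyl (6S)-8-acetoxy-6-methyl-2-(phenylselanyl)-2-{[(1S)-2,6,6-trimethylcyclohex-2-en-1-yl]acetyl}octanoate F7, and H2O2 oxidation with syn-elimination comes back to the route at 14. Any E isomer is then handled by the C9 repair given for step 7.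

Step 2. At 140 °C under acid the allylic alcohol may dehydrate to a diene faster than the ketene acetal rearranges, since the new bond is made next to the quaternary ring carbon. The fallback runs the same chirality transfer as an ester-enolate (Ireland–Claisen) rearrangement, anionic and below 70 °C. It sets out from 2. Ac2O, pyridine and DMAP should give (1R)-2,4,4-trimethylcyclohex-2-en-1-yl acetate F8. LDA and Me3SiCl in THF at −78 °C should give the silyl ketene acetal 1-[(trimethylsilyl)oxy]-1-{[(1R)-2,4,4-trimethylcyclohex-2-en-1-yl]oxy}ethene F9, which on warming to 60 °C should rearrange suprafacially to trimethylsilyl [(1S)-2,6,6-trimethylcyclohex-2-en-1-yl]acetate F10. Aqueous work-up should give [(1S)-2,6,6-trimethylcyclohex-2-en-1-yl]acetic acid F11, and EtI with K2CO3 in DMF comes back to the route at 5.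

**Further compounds**
F1 | step 7 | tert-butyl 15-acetoxy-7-oxo-9-epi-labdan-17-oate (9β-H; C8 unassigned) | CC(=O)OCC[C@@H](C)CC[C@@H]1C(C(=O)OC(C)(C)C)C(=O)C[C@H]2C(C)(C)CCC[C@]12C
F2 | step 7 | tert-butyl 15-acetoxy-7-oxo-8-(phenylselanyl)labdan-17-oate (mixture at C8 and C9) | CC(=O)OCC[C@@H](C)CCC1C([Se]c2ccccc2)(C(=O)OC(C)(C)C)C(=O)C[C@H]2C(C)(C)CCC[C@]12C
F3 | step 7 | tert-butyl (5S,10S,13S)-15-acetoxy-7-oxolabd-8-en-17-oate | CC(=O)OCC[C@@H](C)CCC1=C(C(=O)OC(C)(C)C)C(=O)C[C@H]2C(C)(C)CCC[C@]12C
F4 | step 6 | (3S)-6-hydroxy-3-methylhexyl acetate | CC(=O)OCC[C@@H](C)CCCO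
F5 | step 6 | (3S)-6-iodo-3-methylhexyl acetate | CC(=O)OCC[C@@H](C)CCCI
F6 | step 6 | tert-butyl (6S)-8-acetoxy-6-methyl-2-{[(1S)-2,6,6-trimethylcyclohex-2-en-1-yl]acetyl}octanoate (mixture at C2) | CC(=O)OCC[C@@H](C)CCCC(C(=O)OC(C)(C)C)C(=O)C[C@H]1C(C)(C)CCC=C1C
F7 | step 6 | tert-butyl (6S)-8-acetoxy-6-methyl-2-(phenylselanyl)-2-{[(1S)-2,6,6-trimethylcyclohex-2-en-1-yl]acetyl}octanoate (mixture at C2) | CC(=O)OCC[C@@H](C)CCCC([Se]c1ccccc1)(C(=O)OC(C)(C)C)C(=O)C[C@H]2C(C)(C)CCC=C2C
F8 | step 2 | (1R)-2,4,4-trimethylcyclohex-2-en-1-yl acetate | CC(=O)O[C@@H]1CCC(C)(C)C=C1C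
F9 | step 2 | 1-[(trimethylsilyl)oxy]-1-{[(1R)-2,4,4-trimethylcyclohex-2-en-1-yl]oxy}ethene | C=C(O[Si](C)(C)C)O[C@@H]1CCC(C)(C)C=C1C
F10 | step 2 | trimethylsilyl [(1S)-2,6,6-trimethylcyclohex-2-en-1-yl]acetate | C[Si](C)(C)OC(=O)C[C@H]1C(C)(C)CCC=C1C
F11 | step 2 | [(1S)-2,6,6-trimethylcyclohex-2-en-1-yl]acetic acid | OC(=O)C[C@H]1C(C)(C)CCC=C1C
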